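Cuts (flavan numbering; ring A = C4a–C8a, ring B = 2-aryl, ring C = pyran): first the four O-benzyl groups. Then C2–C3 and O1–C8a of ring C are cut together, which frees ring-B aldehyde 12 and ring-A o-bromostyrene 10. Last come C4a–vinyl (Stille), the side-chain C=O (ionic hydrogenation), the methine–aryl bond (Rh 1,4-addition) and the enone C=C (Claisen–Schmidt).
Enabling feature: C8a is ortho to C4a, and the two-carbon arm C4–C3 on C4a ends exactly where C2 must bond. C3–B/C8a–Br on ring A is therefore a 1,4-ambiphile that matches the C=O dipole of the aldehyde, and an oxygen born on C2 lies six atoms from C8a. Both helpers (B on C3, Br on C8a) leave in the event itself.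
Forward order: halogen pattern on ring A, chalcone, (R)-diarylmethine, CH2, vinyl. The open chain is complete before ring C, the only ring that has to be made, closes in step 9; hydrogenolysis ends the route.
Stereochemistry: the (R)-methine comes from a chiral-diene rhodium catalyst (step 5) and C2 (S) from a chiral bisphosphine on copper (step 9). The centres are remote, so each is set by its own catalyst and neither is touched afterwards.

Key step: step 9

Assumption: the sense of induction of the chiral catalysts on these exact substrates is inferred from the accepted face-selection models; the ligand enantiomer named is the predicted one, and its antipode is equally available.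

Step 1
Reactants: 1 4-bromo-2-hydroxybenzaldehyde
Product: 2 4-bromo-2-hydroxy-5-iodobenzaldehyde
Conditions: NIS, TFA (cat.), MeCN, 0 °C → rt
Reagents that add atoms: N-iodosuccinimide O=C1CCC(=O)N1I
Why: Electrophilic aromatic iodination: OH (para), CHO (meta) and Br (ortho) all direct to C5, and the only other activated site, C3, is wedged between OH and Br.

Step 2
Reactants: 2 4-bromo-2-hydroxy-5-iodobenzaldehyde
Product: 3 2-(benzyloxy)-4-bromo-5-iodobenzaldehyde
Conditions: BnBr, K2CO3, DMF, rt
Reagents that add atoms: benzyl bromide BrCc1ccccc1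
Why: Williamson ether synthesis on the acidic salicylaldehyde phenol, the only site of 2 that is alkylated under carbonate conditions.

Step 3
Reactants: 4 1-[4-(benzyloxy)-2-hydroxyphenyl]ethan-1-one
Product: 5 1-[4-(benzyloxy)-2-methoxyphenyl]ethan-1-one
Conditions: MeI, K2CO3, DMF, 40 °C
Reagents that add atoms: iodomethane CI
Why: Williamson O-methylation; the hydrogen-bonded 2-OH is the only acidic site, and warm DMF with excess MeI overcomes its low reactivity.

Step 4
Reactants: 3 2-(benzyloxy)-4-bromo-5-iodobenzaldehyde; 5 1-[4-(benzyloxy)-2-methoxyphenyl]ethan-1-one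
Product: 6 (E)-chalcone
Conditions: KOH, EtOH–THF, rt
Reagents that add atoms: none
Why: Claisen–Schmidt condensation: 3 cannot enolise, 5 is the only enolisable partner, and E1cB loss of water should give the conjugated (E)-enone under thermodynamic control.

Step 5
Reactants: 6 (E)-chalcone; 7 [4-(benzyloxy)phenyl]boronic acid
Product: 8 (3R)-β,β-diaryl ketone
Conditions: [RhCl(C2H4)2]2 (2.5 mol %), (S,S)-Ph-bod* [(1S,4S)-2,5-diphenylbicyclo[2.2.2]octa-2,5-diene] (5.5 mol %), aq KOH (0.5 equiv), dioxane–H2O, 40 °C
Reagents that add atoms: none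
Why: Hayashi–Miyaura asymmetric 1,4-addition: the aryl–Rh(I) species held by the C2-symmetric diene should carbometalate the enone on its α-si face (Si face of C-β), which sets the (R)-methine, and Rh(I) does not insert into aryl iodides or bromides at this temperature.

Step 6
Reactants: 8 (3R)-β,β-diaryl ketone
Product: 9 (R)-1,1,3-triarylpropane with I on C4a and Br on C8a
Conditions: Et3SiH (3 equiv), TFA–CH2Cl2 (1:4), 0 °C → rt
Reagents that add atoms: none
Why: Ionic hydrogenation (Kursanov–Parnes): the 2,4-dialkoxyphenyl ketone is reduced through a strongly stabilised benzylic cation that silane should trap faster than the unactivated ortho positions of the neighbouring rings can, and the methine two carbons away takes no part.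

Step 7
Reactants: 9 (R)-1,1,3-triarylpropane with I on C4a and Br on C8a
Product: 10 (R)-o-bromostyrene
Conditions: Bu3SnCH=CH2 (1.05 equiv), Pd2(dba)3 (cat.), AsPh3 (cat.), NMP, 40 °C
Reagents that add atoms: tributyl(vinyl)stannane C=C[Sn](CCCC)(CCCC)CCCC
Why: Stille coupling: oxidative addition of Pd(0) to C–I is much faster than to the neighbouring C–Br at 40 °C, so only C4a should be vinylated and the bromide is kept for step 9.

Step 8
Reactants: 11 5-hydroxy-2-methoxybenzaldehyde
Product: 12 5-(benzyloxy)-2-methoxybenzaldehyde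
Conditions: BnBr, K2CO3, DMF, rt
Reagents that add atoms: benzyl bromide BrCc1ccccc1
Why: Williamson ether synthesis on the single free phenol; the non-enolisable aldehyde is inert to carbonate.

Step 9
Reactants: 10 (R)-o-bromostyrene; 12 5-(benzyloxy)-2-methoxybenzaldehyde
Product: 15 tetra-O-benzyl ether of the target, via B-alkyl-9-BBN 13 (not isolated), via secondary alkoxide 14 (not isolated)
Conditions: 9-BBN-H (1.05 equiv), THF, rt → 50 °C; then 12, CuCl (10 mol %), (R)-DTBM-SEGPHOS (11 mol %), KOt-Bu (1.3 equiv), THF–toluene, 0 °C → rt; then 1,10-phenanthroline (20 mol %), 100 °C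
Reagents that add atoms: none
Why: Proposed new method: anti-Markovnikov hydroboration makes ring A a 1,4-ambiphile (nucleophilic C3–B, electrophilic C8a–Br); tert-butoxide-assisted B-to-Cu transmetalation gives a primary alkylcopper(I) bearing the chiral bisphosphine, this inserts the C=O of 12 (C3–C2 bond), and the copper(I) alkoxide 14 so born undergoes intramolecular Ullmann-type O-arylation at C8a–Br (O1–C8a bond), releasing CuBr that KOt-Bu returns to the cycle. The closest known reaction types are copper-catalysed additions of alkyl-9-BBN reagents to enones, allylic electrophiles and CO2, enantioselective 1,2-insertions of aldehydes and ketones into L*Cu–B and L*Cu–C bonds, and copper(I)-catalysed cyclisation of 2-haloaryl alkanols to dihydrobenzofurans and chromans; only their merger in one flask on one metal is new. Ring C closes in the 6-exo sense: the tethered alkoxide brings copper to C8a–Br, a seven-membered C,O-chelated copper(III) species forms, and its C–O reductive elimination gives the six-membered pyran. C2 is the only new stereocentre and is controlled by the ligand, which should expose the Si face of the aldehyde to the alkyl group to give (S); the C2–O bond is not touched in the closure, so the configuration is carried into 15, and the remote (R)-methine is a spectator. The step needs the alkylcopper to choose the aldehyde over its own aryl bromide, which the substrate secures because C3–C8a coupling would give a strained benzocyclobutene, and it needs O-arylation at C8a only, which the tether secures; even a base-induced aryne (C8≡C8a, C8–H lying between Br and O7) would be attacked at C8a, meta to O7, and so give the same product.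

Step 10
Reactants: 15 tetra-O-benzyl ether of the target
Product: 16 target CNP0239474.1
Conditions: H2 (1 atm), 10% Pd/C, EtOAc–EtOH, rt
Reagents that add atoms: none
Why: Catalytic hydrogenolysis of the four primary benzyl aryl ethers; the hindered secondary C2–O1 bond of ring C, the methyl ethers and both stereocentres should persist under neutral conditions at 1 atm if the reaction is stopped after uptake of four equivalents of H2.

Compound list
1 | 4-bromo-2-hydroxybenzaldehyde | O=Cc1ccc(Br)cc1O | starting material
2 | 4-bromo-2-hydroxy-5-iodobenzaldehyde | O=Cc1cc(I)c(Br)cc1O | intermediate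
3 | 2-(benzyloxy)-4-bromo-5-iodobenzaldehyde | O=Cc1cc(I)c(Br)cc1OCc1ccccc1 | intermediate
4 | 1-[4-(benzyloxy)-2-hydroxyphenyl]ethan-1-one | CC(=O)c1ccc(OCc2ccccc2)cc1O | starting material
5 | 1-[4-(benzyloxy)-2-methoxyphenyl]ethan-1-one | CC(=O)c1ccc(OCc2ccccc2)cc1OC | intermediate
6 | (E)-3-[2-(benzyloxy)-4-bromo-5-iodophenyl]-1-[4-(benzyloxy)-2-methoxyphenyl]prop-2-en-1-one | COc1cc(OCc2ccccc2)ccc1C(=O)/C=C/c1cc(I)c(Br)cc1OCc1ccccc1 | intermediate
7 | [4-(benzyloxy)phenyl]boronic acid | OB(O)c1ccc(OCc2ccccc2)cc1 | starting material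
8 | (3R)-3-[2-(benzyloxy)-4-bromo-5-iodophenyl]-1-[4-(benzyloxy)-2-methoxyphenyl]-3-[4-(benzyloxy)phenyl]propan-1-one | COc1cc(OCc2ccccc2)ccc1C(=O)C[C@H](c1ccc(OCc2ccccc2)cc1)c1cc(I)c(Br)cc1OCc1ccccc1 | intermediate
9 | 1-(benzyloxy)-5-bromo-4-iodo-2-{(1R)-3-[4-(benzyloxy)-2-methoxyphenyl]-1-[4-(benzyloxy)phenyl]propyl}benzene | COc1cc(OCc2ccccc2)ccc1CC[C@H](c1ccc(OCc2ccccc2)cc1)c1cc(I)c(Br)cc1OCc1ccccc1 | intermediate
10 | 1-(benzyloxy)-5-bromo-4-ethenyl-2-{(1R)-3-[4-(benzyloxy)-2-methoxyphenyl]-1-[4-(benzyloxy)phenyl]propyl}benzene | COc1cc(OCc2ccccc2)ccc1CC[C@H](c1ccc(OCc2ccccc2)cc1)c1cc(C=C)c(Br)cc1OCc1ccccc1 | intermediate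
11 | 5-hydroxy-2-methoxybenzaldehyde | COc1ccc(O)cc1C=O | starting material
12 | 5-(benzyloxy)-2-methoxybenzaldehyde | COc1ccc(OCc2ccccc2)cc1C=O | intermediate
13 | 9-[2-(aryl)ethyl]-9-borabicyclo[3.3.1]nonane derived from 10 (boron on the terminal carbon C3, (R)-methine unchanged) | COc1cc(OCc2ccccc2)ccc1CC[C@H](c1ccc(OCc2ccccc2)cc1)c1cc(CCB2C3CCCC2CCC3)c(Br)cc1OCc1ccccc1 | intermediate
14 | (S)-1-[5-(benzyloxy)-2-methoxyphenyl]-3-(2-bromoaryl)propan-1-olate, Cu(I)/K alkoxide drawn as the potassium salt, (R)-methine unchanged | COc1cc(OCc2ccccc2)ccc1CC[C@H](c1ccc(OCc2ccccc2)cc1)c1cc(CC[C@H]([O-])c2cc(OCc3ccccc3)ccc2OC)c(Br)cc1OCc1ccccc1.[K+] | intermediate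
15 | (2S)-7-(benzyloxy)-2-[5-(benzyloxy)-2-methoxyphenyl]-6-{(1R)-3-[4-(benzyloxy)-2-methoxyphenyl]-1-[4-(benzyloxy)phenyl]propyl}-3,4-dihydro-2H-chromene | COc1cc(OCc2ccccc2)ccc1CC[C@H](c1ccc(OCc2ccccc2)cc1)c1cc2c(cc1OCc1ccccc1)O[C@H](c1cc(OCc3ccccc3)ccc1OC)CC2 | intermediate
16 | (2S)-2-(5-hydroxy-2-methoxyphenyl)-6-[(1R)-3-(4-hydroxy-2-methoxyphenyl)-1-(4-hydroxyphenyl)propyl]-3,4-dihydro-2H-chromen-7-ol | COc1cc(O)ccc1CC[C@H](c1ccc(O)cc1)c1cc2c(cc1O)O[C@H](c1cc(O)ccc1OC)CC2 | target

Total steps: 10. Longest linear sequence: 8 (steps 1, 2, 4, 5, 6, 7, 9, 10).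

Steps most likely to fail

1. Step 9 (Proposed new method).
- What may go wrong: insertion of the electron-rich aldehyde into the primary alkyl–Cu bond may be slower than hydride transfer from the borate or protodemetalation. Facial selectivity may be poor. The alkoxide may stay bound to boron. β-Hydride loss from the copper alkoxide at 100 °C may erode the configuration at C2.
- Fallback (known chemistry, sets out from 9, returns at 15): vinylmagnesium bromide should add to 12 to give racemic 1-[5-(benzyloxy)-2-methoxyphenyl]prop-2-en-1-ol F1. Heck arylation of this allylic alcohol with the C–I bond of 9 follows under ligand-free phase-transfer conditions (Pd(OAc)2, Bu4NCl, NaHCO3, DMF, 50 °C). β-Hydride elimination towards the carbinol and tautomerisation should give the 3-aryl-1-arylpropan-1-one F2 with the bromide intact. Noyori-type asymmetric transfer hydrogenation (RuCl[(S,S)-TsDPEN](p-cymene), HCO2H–Et3N) should give the (S)-1,3-diarylpropan-1-ol F3. Pd-catalysed intramolecular O-arylation (Pd(OAc)2, 2-(di-tert-butylphosphino)-1,1'-binaphthyl, Cs2CO3, toluene, 70 °C) closes ring C with retention at C2 to give 15.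

2. Step 5.
- What may go wrong: the ortho-benzyloxy group and the two halogens crowd C-β, so carbometalation may be slow, protodeboronation of 7 may win, and facial selectivity on the conformationally mobile acyclic enone may be poor.
- Fallback (sets out from 2, returns at 8): Wittig olefination of 2 with ethyl (triphenylphosphoranylidene)acetate in hot N,N-diethylaniline should give ethyl (E)-3-(4-bromo-2-hydroxy-5-iodophenyl)acrylate F4. This isomerises and lactonises in the same flask to 7-bromo-6-iodocoumarin F5. The rigid lactone is the best-behaved acceptor class for the Hayashi–Miyaura reaction, and 7 with Rh(acac)(C2H4)2/(R)-SEGPHOS (dioxane–H2O, 60 °C) should give (4R)-4-[4-(benzyloxy)phenyl]-7-bromo-6-iodochroman-2-one F6. Aminolysis with MeNH(OMe)·HCl/AlMe3 gives the phenolic Weinreb amide F7, and BnBr/K2CO3 gives its benzyl ether F8. Weinreb ketone synthesis at −20 °C with 4-(benzyloxy)-2-methoxyphenylmagnesium bromide F9 (from purchased 4-(benzyloxy)-1-bromo-2-methoxybenzene and Mg) gives 8.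

3. Step 6.
- What may go wrong: acid may strip benzyl groups. The benzylic cation may close onto a neighbouring ring (Friedel–Crafts, indane formation). The iodide para to the benzyloxy group may be lost by ipso-protonation.
- Fallback (sets out from 8, returns at 9): a cation-free Caglioti-type deoxygenation. TsNHNH2 in warm EtOH should give the N-tosylhydrazone F10. Catecholborane at 0 °C, then NaOAc·3H2O in refluxing CHCl3, reduces the C=N bond and collapses the resulting diazene to the CH2 group of 9.

Further compounds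
F1 | step 9 | 1-[5-(benzyloxy)-2-methoxyphenyl]prop-2-en-1-ol (racemic) | C=CC(O)c1cc(OCc2ccccc2)ccc1OC
F2 | step 9 | 1-[5-(benzyloxy)-2-methoxyphenyl]-3-(4-(benzyloxy)-2-bromo-5-{(1R)-3-[4-(benzyloxy)-2-methoxyphenyl]-1-[4-(benzyloxy)phenyl]propyl}phenyl)propan-1-one | COc1cc(OCc2ccccc2)ccc1CC[C@H](c1ccc(OCc2ccccc2)cc1)c1cc(CCC(=O)c2cc(OCc3ccccc3)ccc2OC)c(Br)cc1OCc1ccccc1
F3 | step 9 | (1S)-alcohol corresponding to F2 | COc1cc(OCc2ccccc2)ccc1CC[C@H](c1ccc(OCc2ccccc2)cc1)c1cc(CC[C@H](O)c2cc(OCc3ccccc3)ccc2OC)c(Br)cc1OCc1ccccc1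
F4 | step 5 | ethyl (E)-3-(4-bromo-2-hydroxy-5-iodophenyl)acrylate | CCOC(=O)/C=C/c1cc(I)c(Br)cc1O
F5 | step 5 | 7-bromo-6-iodo-2H-chromen-2-one | O=c1ccc2cc(I)c(Br)cc2o1
F6 | step 5 | (4R)-4-[4-(benzyloxy)phenyl]-7-bromo-6-iodochroman-2-one | O=C1C[C@H](c2ccc(OCc3ccccc3)cc2)c2cc(I)c(Br)cc2O1
F7 | step 5 | (3R)-3-[4-(benzyloxy)phenyl]-3-(4-bromo-2-hydroxy-5-iodophenyl)-N-methoxy-N-methylpropanamide | CON(C)C(=O)C[C@H](c1ccc(OCc2ccccc2)cc1)c1cc(I)c(Br)cc1O
F8 | step 5 | (3R)-3-[2-(benzyloxy)-4-bromo-5-iodophenyl]-3-[4-(benzyloxy)phenyl]-N-methoxy-N-methylpropanamide | CON(C)C(=O)C[C@H](c1ccc(OCc2ccccc2)cc1)c1cc(I)c(Br)cc1OCc1ccccc1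
F9 | step 5 | 4-(benzyloxy)-2-methoxyphenylmagnesium bromide | COc1cc(OCc2ccccc2)ccc1[Mg]Br
F10 | step 6 | N-tosylhydrazone of 8 | COc1cc(OCc2ccccc2)ccc1C(C[C@H](c1ccc(OCc2ccccc2)cc1)c1cc(I)c(Br)cc1OCc1ccccc1)=NNS(=O)(=O)c1ccc(C)cc1
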